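If a product fills quickly and then rides on its precursor while the pair leaks slowly against the run, you can reckon it from its share and from the leak of the pair, without following the whole network.

    starting material ⇌ target (K1 = 0.27, k1 = 1.0 h⁻¹, Ea1 = 116 kJ mol⁻¹, ΔH1 = 11.0 kJ mol⁻¹)
    target ⇌ isomer of the product A (K2 = 11, k2 = 0.38 h⁻¹, Ea2 = 103 kJ mol⁻¹, ΔH2 = −11.0 kJ mol⁻¹)
    isomer of the product A ⇌ starting material (k3 = 0.073 h⁻¹, Ea3 = 108 kJ mol⁻¹)
    target ⇌ isomer of the product B (K4 = 7.6, k4 = 0.0069 h⁻¹, Ea4 = 118 kJ mol⁻¹, ΔH4 = −7.00 kJ mol⁻¹)
    starting material ⇌ dormant form (K5 = 3.9, k5 = 0.092 h⁻¹, Ea5 = 117 kJ mol⁻¹, ΔH5 = −60.0 kJ mol⁻¹)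
    (constants at 70 °C)

| setting | amber | grey | teal | green |
|---|---|---|---|---|
| starting material | 0.80 M | 0.80 M | 0.80 M | 0.80 M |
| time | 5.0 h | 5.0 h | 5.0 h | 5.0 h |
| remark | at 85 °C until 2.5 h, from then on at 55 °C |  |  |  |
| temperature |  | 55 °C | 70 °C | 85 °C |

- the constants hold at 70 °C; other temperatures follow from the activation energies and enthalpies

1. which flask leads in amount of target, in percent of the starting material charged ("all alike" within 1.5 percentage points) (amber / grey / teal / green / all alike)
2. how much target is there at the end, in percent of the starting material charged: amber
3. how much target is there at the end, in percent of the starting material charged: grey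
4. how much target is there at the end, in percent of the starting material charged: teal
5. how much target is there at the end, in percent of the starting material charged: green

My reckoning, made on grey at 55 °C:

1. The forward rate constant from starting material to target is 0.156 h⁻¹ at this temperature, so in grey target starts forming at 0.125 M h⁻¹.

2. The first slowing is the undoing of that step. Let K be its equilibrium constant, here 0.226. The relaxation half-life of the pair by this step alone, both ways together, is 0.821 h, short against 5.0 h. This gives a relaxation constant μ = 0.845 h⁻¹, and the unfilled part of the balance shrinks to the factor exp(−μt), which is 1.46 % at the end. Target then holds the share s of the pair, 18.5 %. This is a rapid pre-equilibrium.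

3. The second slowing is the leak. The enthalpies 11.0 kJ mol⁻¹ and −11.0 kJ mol⁻¹ cancel, so the equilibrium constant of the step between isomer A and starting material does not change with temperature, and the run from starting material to isomer A follows the activation energy of that step. Starting material leaves for the dormant form at 0.0141 h⁻¹, and target leaves for isomer A at 0.0730 h⁻¹. Starting material leaves for isomer A at 0.0384 h⁻¹, which is more than the exit to the dormant form and more than the exit of target once that is multiplied by K. Weighting each by its member's part of the pair gives λ = 0.0563 h⁻¹, the leak constant: the fraction of the balanced pair lost per hour, returns neglected. The step from target to isomer B stays out of λ; it makes no difference to target in grey.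

4. Over 5.0 h the leak cuts the pair to 75.5 %. Target is then s·(exp(−λt) − exp(−μt)) = 13.7 %. Neglecting returns is fair here, since the leak half-life of 12.3 h is longer than the run.

5. In teal the leak half-life is 2.14 h, shorter than the run, so returns count and my reckoning stops there. The target-to-isomer-A step in green runs 24 times faster than in grey. I give no figures for teal, green or amber, but I commit to grey leading.

The forecast gives 4.2 % for amber, 13.1 % for grey, 6.5 % for teal and 5.4 % for green, and names grey, since “the cool flask keeps the most”. My grey figure stands 0.60 percentage points above it.

The simulation gives 4.28 % for amber, 13.7 % for grey, 6.60 % for teal and 5.33 % for green, and grey leads.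

In grey, target stood at 14.0 % by 2.50 h and at 13.7 % by 5.00 h. Meanwhile the leak ran: starting material went from 73.4 % to 62.9 %, and isomer A from 9.61 % to 18.0 %. The pair ended at 76.6 %, where λ gave 75.5 %.

Take the neighbour flask, like grey but kept at 40 °C. There K = 0.187, λ = 0.00827 h⁻¹ and μ = 0.129 h⁻¹, so the same formula gives 6.85 %. The simulation gives 7.14 %.

The numbers of this flask are made up; the result is computed.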